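The target is read as a ring-opened 7-oxabicyclo[2.2.1]heptan-2-one. In the cyclohexenone ring (C1 carbonyl, C2=C3 alkene) the tertiary carbinol oxygen on C6 and the enone β-carbon C3 stand 1,4 to each other, so a furan oxygen can become the C6 hydroxyl. A catalytic enantioselective Diels–Alder reaction of (3-methoxyfuran-2-yl)methyl benzoate with (E)-β-acetoxyvinyl phenyl ketone forges C3–C4 and C5–C6 in one operation and sets C4, C5 and C6. The furan supplies C1, C2, C3, C6 and the bridging oxygen; the E-alkene supplies the trans C4/C5 pair. Baeyer–Villiger oxidation then turns the C4 benzoyl group into the benzoate, and β-elimination of the oxygen bridge releases enone and tertiary alcohol.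

Key step: step 3

Assumption: 3-methoxyfuran and 1-phenylprop-2-yn-1-one are taken as purchasable; the facial sense of the boron catalyst is assigned from the α-C–H···O binding model for s-trans enones, and its mirror image is equally available.

Numbering: the target is numbered as a cyclohex-2-en-1-one. The bicyclic intermediates are numbered as 7-oxabicyclo[2.2.1]heptanes, whose C1, C2, C3, C4, C5, C6 become target C6, C1, C2, C3, C4, C5.

Step 1
Reactants: 1 1-phenylprop-2-yn-1-one
Product: 2 (E)-3-oxo-3-phenylprop-1-en-1-yl acetate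
Conditions: AcOH, N-methylmorpholine (cat.), CH2Cl2, 0 °C to rt
Reagents that add atoms: acetic acid, CC(=O)O
Why: Tertiary-amine-catalysed conjugate addition of a carboxylic acid to an ynone (addition–elimination through the β-ammonium enone) should give the thermodynamically preferred E-enol ester; no stereocentre is formed.

Step 2
Reactants: 3 3-methoxyfuran
Product: 6 (3-methoxyfuran-2-yl)methyl benzoate, via (3-methoxyfuran-2-yl)lithium 4 (not isolated), via lithium (3-methoxyfuran-2-yl)methanolate 5 (not isolated)
Conditions: n-BuLi, THF, −78 to 0 °C; (CH2O)n, −78 °C to rt; BzCl, 0 °C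
Reagents that add atoms: formaldehyde (from paraformaldehyde), C=O; benzoyl chloride, O=C(Cl)c1ccccc1
Why: Directed lithiation at C2 (flanked by the ring oxygen and the methoxy group), 1,2-addition to formaldehyde and O-acylation of the lithium alkoxide in one pot should give the diene, which is kept cold and free of acid; no stereocentre is formed.

Step 3
Reactants: 6 (3-methoxyfuran-2-yl)methyl benzoate, 2 (E)-3-oxo-3-phenylprop-1-en-1-yl acetate
Product: 8 [(1S,4S,5R,6S)-6-acetoxy-5-benzoyl-2,2-dimethoxy-7-oxabicyclo[2.2.1]heptan-1-yl]methyl benzoate, via enol-ether cycloadduct 7 (not isolated)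
Conditions: (R)-3,3-diphenyl-1-(2-methylphenyl)tetrahydro-1H,3H-pyrrolo[1,2-c][1,3,2]oxazaborole (20 mol %), HN(SO2CF3)2 (20 mol %), CH2Cl2, −78 °C; then MeOH, pyridinium p-toluenesulfonate (cat.), −40 to 0 °C; Et3N
Reagents that add atoms: methanol, CO
Why: Normal-demand Diels–Alder reaction: the s-trans enone, activated by coordination of its ketone oxygen to the chiral boron cation, adds across furan C2 and C5 in a concerted but asynchronous (4π+2π) process in which the bond from furan C2 to the acetoxy-bearing β-carbon runs ahead. The closest known reactions are the oxazaborolidinium-catalysed enantioselective Diels–Alder additions of furans and 2-silyloxydienes to acrylates and enones and the cycloadditions of 3-alkoxyfurans. The only ring closed is the six-membered carbocycle (which completes the 7-oxabicyclo[2.2.1]heptene), and it closes by suprafacial–suprafacial cycloaddition of a cyclic diene, not by an exo or endo chain cyclisation. C1 and C4 follow from addition to one face of the planar furan, the trans C5/C6 relationship is copied from the E-alkene, and the endo preference of the Lewis-acid-bound benzoyl group should put it endo and the acetate exo, syn to the oxygen bridge that becomes the tertiary OH. The absolute sense comes from the catalyst, whose cis-phenyl group covers one face of the enone held by B–O coordination and an α-C–H···O contact, so that the diene should add to the Re face of the benzoyl-bearing carbon and give (1S,4S,5R,6S)-7. The step needs regiocontrol, secured by the 3-methoxy group, which makes furan C2 the nucleophilic terminus and pairs it with the electrophilic β-carbon of the enone; methanol then adds to the enol ether to give the dimethyl ketal, which stops retro-cycloaddition and masks the future C1 ketone from the peracid of step 4.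

Step 4
Reactants: 8 [(1S,4S,5R,6S)-6-acetoxy-5-benzoyl-2,2-dimethoxy-7-oxabicyclo[2.2.1]heptan-1-yl]methyl benzoate
Product: 9 [(1S,4S,5R,6S)-6-acetoxy-5-(benzoyloxy)-2,2-dimethoxy-7-oxabicyclo[2.2.1]heptan-1-yl]methyl benzoate
Conditions: (CF3CO)2O, urea·H2O2, Na2HPO4, CH2Cl2, 0 °C to rt
Reagents that add atoms: trifluoroperacetic acid, OOC(=O)C(F)(F)F (made in the flask from trifluoroacetic anhydride, O=C(OC(=O)C(F)(F)F)C(F)(F)F, and urea–hydrogen peroxide, NC(N)=O.OO)
Why: Baeyer–Villiger oxidation, in which the secondary ring carbon C5 should migrate in preference to phenyl and with retention, so that the endo benzoyl group becomes the endo benzoate while the ketal and the esters are inert to the buffered peracid.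

Step 5
Reactants: 9 [(1S,4S,5R,6S)-6-acetoxy-5-(benzoyloxy)-2,2-dimethoxy-7-oxabicyclo[2.2.1]heptan-1-yl]methyl benzoate
Product: 10 [(1S,4S,5R,6S)-6-acetoxy-5-(benzoyloxy)-2-oxo-7-oxabicyclo[2.2.1]heptan-1-yl]methyl benzoate
Conditions: CF3CO2H/H2O (9:1), CH2Cl2, 0 °C to rt
Reagents that add atoms: water, O
Why: Acid-catalysed ketal hydrolysis, for which strong acid is chosen because the α-oxygen bridge slows ionisation; the esters and the oxygen bridge should survive and no stereocentre changes.

Step 6
Reactants: 10 [(1S,4S,5R,6S)-6-acetoxy-5-(benzoyloxy)-2-oxo-7-oxabicyclo[2.2.1]heptan-1-yl]methyl benzoate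
Product: 13 2-O-acetylzeylenone, (4R,5S,6S)-5-acetoxy-4-(benzoyloxy)-6-[(benzoyloxy)methyl]-6-hydroxycyclohex-2-en-1-one, via trimethylsilyl enol ether 11 (not isolated), via ring-opened trimethylsilyl ether 12 (not isolated)
Conditions: Me3SiOSO2CF3, Et3N, CH2Cl2, −20 to 0 °C; then 1 M HCl, THF, 0 °C
Reagents that add atoms: none
Why: Silyl-triflate-mediated β-elimination of the oxygen bridge (E1cB-type opening through the bicyclic C2 silyl enol ether, a known reaction of 7-oxabicyclo[2.2.1]heptan-2-ones) should give the target C2=C3 enone and release the bridge oxygen as the C6 silyl ether, cleaved in the acidic work-up; target C4, C5 and C6 are not touched.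

Compound list
1 | 1-phenylprop-2-yn-1-one | C#CC(=O)c1ccccc1 | starting material
2 | (E)-3-oxo-3-phenylprop-1-en-1-yl acetate | CC(=O)O/C=C/C(=O)c1ccccc1 | intermediate
3 | 3-methoxyfuran | COc1ccoc1 | starting material
4 | (3-methoxyfuran-2-yl)lithium | COc1ccoc1[Li] | intermediate (not isolated)
5 | lithium (3-methoxyfuran-2-yl)methanolate | COc1ccoc1CO[Li] | intermediate (not isolated)
6 | (3-methoxyfuran-2-yl)methyl benzoate | COc1ccoc1COC(=O)c1ccccc1 | intermediate
7 | [(1S,4S,5R,6S)-6-acetoxy-5-benzoyl-2-methoxy-7-oxabicyclo[2.2.1]hept-2-en-1-yl]methyl benzoate (exo acetate, endo benzoyl) | COC1=C[C@@H]2O[C@@]1(COC(=O)c1ccccc1)[C@@H](OC(C)=O)[C@@H]2C(=O)c1ccccc1 | intermediate (not isolated)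
8 | [(1S,4S,5R,6S)-6-acetoxy-5-benzoyl-2,2-dimethoxy-7-oxabicyclo[2.2.1]heptan-1-yl]methyl benzoate | COC1(OC)C[C@@H]2O[C@@]1(COC(=O)c1ccccc1)[C@@H](OC(C)=O)[C@@H]2C(=O)c1ccccc1 | intermediate
9 | [(1S,4S,5R,6S)-6-acetoxy-5-(benzoyloxy)-2,2-dimethoxy-7-oxabicyclo[2.2.1]heptan-1-yl]methyl benzoate | COC1(OC)C[C@@H]2O[C@@]1(COC(=O)c1ccccc1)[C@@H](OC(C)=O)[C@@H]2OC(=O)c1ccccc1 | intermediate
10 | [(1S,4S,5R,6S)-6-acetoxy-5-(benzoyloxy)-2-oxo-7-oxabicyclo[2.2.1]heptan-1-yl]methyl benzoate | O=C1C[C@@H]2O[C@@]1(COC(=O)c1ccccc1)[C@@H](OC(C)=O)[C@@H]2OC(=O)c1ccccc1 | intermediate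
11 | [(1S,4S,5R,6S)-6-acetoxy-5-(benzoyloxy)-2-[(trimethylsilyl)oxy]-7-oxabicyclo[2.2.1]hept-2-en-1-yl]methyl benzoate | C[Si](C)(C)OC1=C[C@@H]2O[C@@]1(COC(=O)c1ccccc1)[C@@H](OC(C)=O)[C@@H]2OC(=O)c1ccccc1 | intermediate (not isolated)
12 | (4R,5S,6S)-5-acetoxy-4-(benzoyloxy)-6-[(benzoyloxy)methyl]-6-[(trimethylsilyl)oxy]cyclohex-2-en-1-one | CC(=O)O[C@H]1[C@H](OC(=O)c2ccccc2)C=CC(=O)[C@]1(O[Si](C)(C)C)COC(=O)c1ccccc1 | intermediate (not isolated)
13 | 2-O-acetylzeylenone, (4R,5S,6S)-5-acetoxy-4-(benzoyloxy)-6-[(benzoyloxy)methyl]-6-hydroxycyclohex-2-en-1-one | CC(=O)O[C@H]1[C@H](OC(=O)c2ccccc2)C=CC(=O)[C@]1(O)COC(=O)c1ccccc1 | target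

Total step count: 6. Longest linear sequence: 5 steps (3 → 6 → 8 → 9 → 10 → 13).

Steps most likely to fail

Step 3. The cationic boron Lewis acid may ionise or polymerise the electron-rich furfuryl benzoate, and the addition may stop at the Michael stage or proceed with poor endo or facial selectivity. The fallback sets out from 6 and 2 and comes back at 8. The two are combined without catalyst (CH2Cl2, 12 kbar, rt), relying on the innate reactivity of the 3-alkoxyfuran, and the product is trapped with MeOH and pyridinium p-toluenesulfonate as before. This should give the cycloadduct 7 together with the mirror-image enol-ether cycloadduct F1 and, after the trap, racemic ketal, that is 8 together with the mirror-image ketal F2. Preparative chromatography on a chiral stationary phase (amylose tris(3,5-dimethylphenylcarbamate), CO2/MeOH) then delivers 8.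

Step 4. Phenyl migration may compete, because the migrating ring carbon is deactivated by two β-oxygen substituents; this would insert oxygen on the wrong side of the carbonyl group. The fallback sets out from 8 and comes back at 9. Soft enolisation (t-BuMe2SiOSO2CF3, Et3N, CH2Cl2, −78 °C) should give the tert-butyldimethylsilyl enol ether F3. Ozonolysis (O3, CH2Cl2/MeOH, −78 °C; Me2S) cleaves the exocyclic enol ether to the C5 ketone F4. NaBH4 (MeOH, −40 °C) should deliver hydride from the exo face and give the endo C5 alcohol F5, and BzCl, pyridine and 4-(dimethylamino)pyridine give 9.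

Step 6. After the bridge has opened, the amine and the silyl triflate may remove the γ-hydrogen of the enone, which leads to loss of acetate or to epimerisation at target C4. The fallback sets out from 10 and comes back at 13. Bromination at C3 (pyridinium tribromide, AcOH/CH2Cl2, rt) should give the exo C3 bromo ketone F6. Zinc dust (NH4Cl, EtOH/THF, 0 °C) then forms the zinc enolate, which expels the bridging oxygen by reductive β-elimination under non-basic conditions and gives 13 after aqueous work-up.

Further compounds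
F1 | step 3 | [(1R,4R,5S,6R)-6-acetoxy-5-benzoyl-2-methoxy-7-oxabicyclo[2.2.1]hept-2-en-1-yl]methyl benzoate (mirror image of 7, not isolated) | COC1=C[C@H]2O[C@]1(COC(=O)c1ccccc1)[C@H](OC(C)=O)[C@H]2C(=O)c1ccccc1
F2 | step 3 | [(1R,4R,5S,6R)-6-acetoxy-5-benzoyl-2,2-dimethoxy-7-oxabicyclo[2.2.1]heptan-1-yl]methyl benzoate (mirror image of 8) | COC1(OC)C[C@H]2O[C@]1(COC(=O)c1ccccc1)[C@H](OC(C)=O)[C@H]2C(=O)c1ccccc1
F3 | step 4 | [(1S,4S,6S)-6-acetoxy-5-{[tert-butyl(dimethyl)silyl]oxy(phenyl)methylidene}-2,2-dimethoxy-7-oxabicyclo[2.2.1]heptan-1-yl]methyl benzoate | COC1(OC)C[C@@H]2O[C@@]1(COC(=O)c1ccccc1)[C@@H](OC(C)=O)C2=C(O[Si](C)(C)C(C)(C)C)c1ccccc1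
F4 | step 4 | [(1S,4S,6R)-6-acetoxy-2,2-dimethoxy-5-oxo-7-oxabicyclo[2.2.1]heptan-1-yl]methyl benzoate | COC1(OC)C[C@@H]2O[C@@]1(COC(=O)c1ccccc1)[C@@H](OC(C)=O)C2=O
F5 | step 4 | [(1S,4S,5R,6S)-6-acetoxy-5-hydroxy-2,2-dimethoxy-7-oxabicyclo[2.2.1]heptan-1-yl]methyl benzoate (endo alcohol) | COC1(OC)C[C@@H]2O[C@@]1(COC(=O)c1ccccc1)[C@@H](OC(C)=O)[C@@H]2O
F6 | step 6 | [(1S,3R,4R,5S,6S)-6-acetoxy-5-(benzoyloxy)-3-bromo-2-oxo-7-oxabicyclo[2.2.1]heptan-1-yl]methyl benzoate (exo bromide) | O=C1[C@H](Br)[C@@H]2O[C@@]1(COC(=O)c1ccccc1)[C@@H](OC(C)=O)[C@@H]2OC(=O)c1ccccc1
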